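**Retrosynthetic overview**
- Target ⇐ (2R,4R)-flavan-4-ol by ionic deoxygenation at C4 ⇐ racemic flavanone, from which a chiral transfer-hydrogenation catalyst picks out the 2R enantiomer.
- Racemic flavanone ⇐ 3-cinnamoyl-4-methoxy-6-(homoprenyl)-2-pyrone in one base-mediated operation: the pyrone opens, a Dieckmann closure builds aromatic ring A, and the new 2'-phenoxide closes ring C by oxa-Michael addition.
- The pyrone substitution fixes the A-ring pattern: 4-OMe becomes 5-OMe, the lactone C=O becomes O1, the ring-oxygen carbon becomes 7-OH, and the side-chain CH2 becomes C8 carrying the prenyl group.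
- Pyrone chalcone ⇐ triacetic acid lactone by lateral prenylation, C3-acetylation, aldol condensation with 3-hydroxy-5-methoxybenzaldehyde and O-methylation.
- Ring order: B is bought; A and C form together in step 5.

Assumption: the stereocentre of the target is 2R (CIP reading of the given SMILES); triacetic acid lactone, prenyl bromide, acetic acid and 3-hydroxy-5-methoxybenzaldehyde are bought.

**Step 1**
Reactants: 1 4-hydroxy-6-methyl-2H-pyran-2-one (triacetic acid lactone); 2 1-bromo-3-methylbut-2-ene (prenyl bromide)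
Product: 3 4-hydroxy-6-(4-methylpent-3-en-1-yl)-2H-pyran-2-one
Conditions: LDA (2.2 equiv), THF, −78 °C; then 2, −78 → 0 °C; aq. HCl
Reagents that add atoms: none
Why: Dianion alkylation: the second deprotonation gives the 6-CH2 carbanion, the most nucleophilic site, which displaces the primary allylic bromide (SN2, lateral γ-alkylation); no stereocentre.

**Step 2**
Reactants: 3 4-hydroxy-6-(4-methylpent-3-en-1-yl)-2H-pyran-2-one; 4 acetic acid
Product: 5 3-acetyl-4-hydroxy-6-(4-methylpent-3-en-1-yl)-2H-pyran-2-one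
Conditions: DCC (1.2 equiv), DMAP (0.3 equiv), toluene, rt → 50 °C
Reagents that add atoms: none
Why: Steglich-type O-acylation followed by DMAP-mediated O→C acyl migration (Fries-type) to C3 gives the chelated 3-acyl-4-hydroxypyrone, as in the preparation of dehydroacetic acid analogues; no stereocentre.

**Step 3**
Reactants: 5 3-acetyl-4-hydroxy-6-(4-methylpent-3-en-1-yl)-2H-pyran-2-one; 6 3-hydroxy-5-methoxybenzaldehyde
Product: 7 4-hydroxy-3-[(2E)-3-(3-hydroxy-5-methoxyphenyl)prop-2-enoyl]-6-(4-methylpent-3-en-1-yl)-2H-pyran-2-one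
Conditions: piperidine (0.2 equiv), CHCl3, reflux, Dean–Stark
Reagents that add atoms: none
Why: Amine-catalysed aldol (Claisen–Schmidt) condensation at the acetyl methyl, the standard route to dehydroacetic-acid chalcones; dehydration gives the conjugated E-enone and the free phenol is tolerated; no stereocentre.

**Step 4**
Reactants: 7 4-hydroxy-3-[(2E)-3-(3-hydroxy-5-methoxyphenyl)prop-2-enoyl]-6-(4-methylpent-3-en-1-yl)-2H-pyran-2-one
Product: 8 3-[(2E)-3-(3-hydroxy-5-methoxyphenyl)prop-2-enoyl]-4-methoxy-6-(4-methylpent-3-en-1-yl)-2H-pyran-2-one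
Conditions: TMSCHN2 (1.1 equiv), toluene/MeOH 4:1, 0 °C → rt
Reagents that add atoms: (trimethylsilyl)diazomethane, C[Si](C)(C)C=[N+]=[N-] (supplies the O-methyl carbon)
Why: Diazoalkane O-methylation is gated by proton transfer, so the vinylogous acid (pKa about 5) is methylated and the phenol (pKa about 10) is left free; this methyl ether becomes the 5-OMe group; no stereocentre.

**Step 5**
Reactants: 8 3-[(2E)-3-(3-hydroxy-5-methoxyphenyl)prop-2-enoyl]-4-methoxy-6-(4-methylpent-3-en-1-yl)-2H-pyran-2-one
Product: 11 rac-7-hydroxy-2-(3-hydroxy-5-methoxyphenyl)-5-methoxy-8-(3-methylbut-2-en-1-yl)-2,3-dihydro-4H-chromen-4-one, via ring-opened keto ester 9 (not isolated), via chalcone 10 (not isolated)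
Conditions: NaOMe (4 equiv), MeOH, reflux; then aq. HCl to pH 4
Reagents that add atoms: sodium methoxide/methanol, [Na+].[O-]C (its MeO group is held only in intermediate 9 and leaves again as methanol; 11 keeps no reagent atom)
Why: Proposed new method: methoxide opens the 2-pyrone at C2 to keto ester 9, the ketone α'-enolate (the former 6-CH2, carrying the prenyl unit) closes onto the cis-disposed ester in a Dieckmann (Claisen) condensation and the trione tautomerises to the aromatic chalcone 10 (ring A), whose 2'-phenoxide then adds to the enone in a 6-endo oxa-Michael reaction (ring C); the closest known reaction types are the alkoxide-mediated Michael–Dieckmann synthesis of dihydroresorcinols (a ketone α'-carbon acylated by an ester although a more acidic site is present), the base-induced Claisen cyclisation of triketide pyrones to phloroglucinols, and the alkaline isomerisation of 2'-hydroxy-6'-methoxychalcones to flavanones; C2 is formed without control (racemic).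

**Step 6**
Reactants: 11 rac-7-hydroxy-2-(3-hydroxy-5-methoxyphenyl)-5-methoxy-8-(3-methylbut-2-en-1-yl)-2,3-dihydro-4H-chromen-4-one
Product: 12 (2R,4R)-2-(3-hydroxy-5-methoxyphenyl)-5-methoxy-8-(3-methylbut-2-en-1-yl)-3,4-dihydro-2H-chromene-4,7-diol
Conditions: RuCl[(R,R)-TsDPEN](p-cymene) (1 mol %), HCO2H/Et3N 5:2, EtOAc, rt, stopped at about 50% conversion
Reagents that add atoms: none
Why: Noyori–Ikariya asymmetric transfer hydrogenation run as a kinetic resolution: the (R,R) catalyst delivers hydride to the face that gives 4R, which is the favoured axial, cis-forming approach only for (2R)-11, so 2R is selected and 4R is set while (2S)-11 stays behind (it can be racemised with NaOMe through 10 and recycled); the prenyl alkene is inert to the metal hydride.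

**Step 7**
Reactants: 12 (2R,4R)-2-(3-hydroxy-5-methoxyphenyl)-5-methoxy-8-(3-methylbut-2-en-1-yl)-3,4-dihydro-2H-chromene-4,7-diol
Product: 13 (2R)-2-(3-hydroxy-5-methoxyphenyl)-5-methoxy-8-(3-methylbut-2-en-1-yl)-3,4-dihydro-2H-chromen-7-ol
Conditions: Et3SiH (5 equiv), TFA (3 equiv), CH2Cl2, −40 °C
Reagents that add atoms: none
Why: Ionic hydrogenation: the 4-hydroxyl (ortho to O1 and 5-OMe, para to 7-OH) ionises at low temperature to a strongly stabilised benzylic cation that takes hydride from the silane; C2 is not part of the cation and stays R, and the prenyl alkene is not protonated at −40 °C with this amount of acid.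

**Compound list**
1 | 4-hydroxy-6-methyl-2H-pyran-2-one | CC1=CC(O)=CC(=O)O1 | starting material
2 | 1-bromo-3-methylbut-2-ene | CC(C)=CCBr | starting material
3 | 4-hydroxy-6-(4-methylpent-3-en-1-yl)-2H-pyran-2-one | CC(C)=CCCC1=CC(O)=CC(=O)O1 | intermediate
4 | acetic acid | CC(O)=O | starting material
5 | 3-acetyl-4-hydroxy-6-(4-methylpent-3-en-1-yl)-2H-pyran-2-one | CC(=O)C1=C(O)C=C(CCC=C(C)C)OC1=O | intermediate
6 | 3-hydroxy-5-methoxybenzaldehyde | COc1cc(O)cc(C=O)c1 | starting material
7 | 4-hydroxy-3-[(2E)-3-(3-hydroxy-5-methoxyphenyl)prop-2-enoyl]-6-(4-methylpent-3-en-1-yl)-2H-pyran-2-one | COc1cc(O)cc(/C=C/C(=O)C2=C(O)C=C(CCC=C(C)C)OC2=O)c1 | intermediate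
8 | 3-[(2E)-3-(3-hydroxy-5-methoxyphenyl)prop-2-enoyl]-4-methoxy-6-(4-methylpent-3-en-1-yl)-2H-pyran-2-one | COc1cc(O)cc(/C=C/C(=O)C2=C(OC)C=C(CCC=C(C)C)OC2=O)c1 | intermediate
9 | methyl (2E)-2-[(2E)-3-(3-hydroxy-5-methoxyphenyl)prop-2-enoyl]-3-methoxy-9-methyl-5-oxodeca-2,8-dienoate | COC(=O)/C(C(=O)/C=C/c1cc(O)cc(OC)c1)=C(/OC)CC(=O)CCC=C(C)C | intermediate
10 | (2E)-1-[2,4-dihydroxy-6-methoxy-3-(3-methylbut-2-en-1-yl)phenyl]-3-(3-hydroxy-5-methoxyphenyl)prop-2-en-1-one | COc1cc(O)cc(/C=C/C(=O)c2c(OC)cc(O)c(CC=C(C)C)c2O)c1 | intermediate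
11 | rac-7-hydroxy-2-(3-hydroxy-5-methoxyphenyl)-5-methoxy-8-(3-methylbut-2-en-1-yl)-2,3-dihydro-4H-chromen-4-one (racemate) | COc1cc(O)cc(C2CC(=O)c3c(OC)cc(O)c(CC=C(C)C)c3O2)c1 | intermediate
12 | (2R,4R)-2-(3-hydroxy-5-methoxyphenyl)-5-methoxy-8-(3-methylbut-2-en-1-yl)-3,4-dihydro-2H-chromene-4,7-diol | COc1cc(O)cc([C@H]2C[C@@H](O)c3c(OC)cc(O)c(CC=C(C)C)c3O2)c1 | intermediate
13 | (2R)-2-(3-hydroxy-5-methoxyphenyl)-5-methoxy-8-(3-methylbut-2-en-1-yl)-3,4-dihydro-2H-chromen-7-ol | COc1cc(O)cc([C@H]2CCc3c(OC)cc(O)c(CC=C(C)C)c3O2)c1 | target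

**Step count:** 7 steps in total. Longest linear sequence: 7 steps (1 → 3 → 5 → 7 → 8 → 11 → 12 → 13). The kinetic resolution in step 6 gives at most half of the material per pass.

**Steps most likely to fail**

Step 5 (ring A and ring C in one operation). The ring-opened intermediate may lose the cinnamoyl group by retro-Claisen cleavage, or close onto the enone carbonyl instead of the ester. The fallback builds ring A before the enone exists and closes ring C afterwards. It sets out from 5: O-methylation (Me2SO4, K2CO3, acetone) gives 3-acetyl-4-methoxy-6-(4-methylpent-3-en-1-yl)-2H-pyran-2-one F1. Mg(OMe)2 in MeOH converts it into 1-[2,4-dihydroxy-6-methoxy-3-(3-methylbut-2-en-1-yl)phenyl]ethan-1-one F2. Claisen–Schmidt condensation of F2 with 6 (KOH, EtOH) gives chalcone 10, which is cyclised (NaOAc, EtOH, reflux) to 11, where the route resumes.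

Step 6 (kinetic resolution). The electron-rich ketone with its free phenols may be slow with the catalyst, or the selectivity factor may be low. The fallback gives up catalytic resolution. It sets out from 11: the enantiomers are separated by preparative chromatography on a chiral stationary phase to give (2R)-7-hydroxy-2-(3-hydroxy-5-methoxyphenyl)-5-methoxy-8-(3-methylbut-2-en-1-yl)-2,3-dihydro-4H-chromen-4-one F3; the 2S isomer is racemised with base and recycled. Reduction of F3 with NaBH4 (MeOH, 0 °C; axial attack gives the cis alcohol) rejoins the route at 12.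

Step 4 (selective O-methylation). TMSCHN2 may also methylate the phenol or attack another oxygen of the chelated triketone system. The fallback masks the phenol so that a hard methylating agent can be used. It sets out from 6: silylation (TBSCl, imidazole, DMF) gives 3-[(tert-butyldimethylsilyl)oxy]-5-methoxybenzaldehyde F4. Condensation with 5 as in step 3 gives the silyl-protected pyrone chalcone F5, and Me2SO4/K2CO3 in acetone gives its 4-methyl ether F6. Under the NaOMe/MeOH conditions of step 5 the aryl silyl ether is cleaved during the cascade, so the route is rejoined at 11.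

**Further compounds**
F1 | step 5 | 3-acetyl-4-methoxy-6-(4-methylpent-3-en-1-yl)-2H-pyran-2-one | CC(=O)C1=C(OC)C=C(CCC=C(C)C)OC1=O
F2 | step 5 | 1-[2,4-dihydroxy-6-methoxy-3-(3-methylbut-2-en-1-yl)phenyl]ethan-1-one | CC(=O)c1c(OC)cc(O)c(CC=C(C)C)c1O
F3 | step 6 | (2R)-7-hydroxy-2-(3-hydroxy-5-methoxyphenyl)-5-methoxy-8-(3-methylbut-2-en-1-yl)-2,3-dihydro-4H-chromen-4-one | COc1cc(O)cc([C@H]2CC(=O)c3c(OC)cc(O)c(CC=C(C)C)c3O2)c1
F4 | step 4 | 3-[(tert-butyldimethylsilyl)oxy]-5-methoxybenzaldehyde | COc1cc(O[Si](C)(C)C(C)(C)C)cc(C=O)c1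
F5 | step 4 | 3-[(2E)-3-{3-[(tert-butyldimethylsilyl)oxy]-5-methoxyphenyl}prop-2-enoyl]-4-hydroxy-6-(4-methylpent-3-en-1-yl)-2H-pyran-2-one | COc1cc(O[Si](C)(C)C(C)(C)C)cc(/C=C/C(=O)C2=C(O)C=C(CCC=C(C)C)OC2=O)c1
F6 | step 4 | 3-[(2E)-3-{3-[(tert-butyldimethylsilyl)oxy]-5-methoxyphenyl}prop-2-enoyl]-4-methoxy-6-(4-methylpent-3-en-1-yl)-2H-pyran-2-one | COc1cc(O[Si](C)(C)C(C)(C)C)cc(/C=C/C(=O)C2=C(OC)C=C(CCC=C(C)C)OC2=O)c1
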